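If both mirror-image substrates are consumed first order by one catalyst, their logarithmic rates share whatever time dependence that catalyst has and differ by a constant factor, s. The fractions left then obey f_left = f_right^s at every moment, however the rate wanders.

| setting | Sunday's | Monday's | birch | maple |
|---|---|---|---|---|
| left-handed substrate | 13 mM | 30 mM | 20 mM | 20 mM |
| right-handed substrate | 13 mM | 30 mM | 20 mM | 20 mM |
| gas | 2.9 mM (held) | 2.9 mM (held) | 2.9 mM (held) | 2.9 mM (held) |
| precatalyst | 58 µM | 58 µM | 58 µM | 58 µM |
| added ligand | 81 µM | 81 µM | 81 µM | 81 µM |
| remark | run made earlier | run made earlier |  |  |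
| time |  |  | 1.5 h | 5.0 h |

| run | time / min | right-handed substrate / % | left-handed substrate / % |
|---|---|---|---|
| Sunday's | 4.00 | 50.3 | 49.9 |
| Sunday's | 6.00 | 50.0 | 50.2 |
| Sunday's | 10.0 | 49.7 | 49.3 |
| Sunday's | 15.0 | 49.4 | 49.3 |
| Sunday's | 25.0 | 48.8 | 47.4 |
| Sunday's | 40.0 | 47.8 | 44.6 |
| Sunday's | 50.0 | 46.6 | 42.3 |
| Monday's | 4.00 | 49.8 | 49.7 |
| Monday's | 6.00 | 50.3 | 49.8 |
| Monday's | 10.0 | 49.7 | 49.8 |
| Monday's | 15.0 | 49.6 | 49.6 |
| Monday's | 25.0 | 49.4 | 47.7 |
| Monday's | 40.0 | 48.0 | 45.0 |
| Monday's | 50.0 | 47.1 | 42.2 |

(scatter of a reading: 0.3 percentage points)

- catalyst is single-handed; left-handed substrate and right-handed substrate are mirror images of each other, charged as a racemate, each of them at the stated concentration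
- at the start none of the gas is in solution
- an excess is below zero if the other one leads

- which of the two ends with the higher excess of right-handed substrate over left-handed substrate among what is left of the two ("neither" if they lie within 2 percentage points) (birch / maple / neither)
- excess of right-handed substrate over left-handed substrate among what is left of the two at the end, birch
- excess of right-handed substrate over left-handed substrate among what is left of the two at the end, maple

The curves at 13 mM and 30 mM coincide within scatter, so first order stands. Averaging both runs at 50.0 min gives s = 2.59, the selectivity factor: the logarithm of the left-handed fraction left over that of the right-handed fraction left. With equal charges, the excess is (f_right − f_left)/(f_right + f_left). So s turns a single clock, x = −ln f_left, into the excess, and the dispute is over that clock.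

The forecast's author holds that a lag is followed by a nearly steady rate. I hold that the rate is still rising, roughly in proportion to time, so x grows as t squared. The readings give x = 0.0502 at 25.0 min, 0.110 at 40.0 min and 0.168 at 50.0 min. The slope grows from 0.00397 /min to 0.00586 /min, which is my ground.

My clock gives birch x = 0.546, hence an excess of 16.6%. For maple it gives x = 6.06 and 95.3%, which I take as an upper estimate, for maple's time is 6.00 times that of the last reading.

The forecast also has maple leading, with 11% (9% to 14%) for birch and 41% (30% to 54%) for maple. Its caution: “This is a long extrapolation, and catalyst lifetime is untested.”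

The simulation gives maple, with 16.5% in birch and 83.4% in maple, both above the forecast's ranges.

    partner + catalyst + right-handed substrate → catalyst + right-handed product (k = 90000 /M²/min)
    partner + catalyst + left-handed substrate → catalyst + left-handed product (k = 2.50 × 10⁵ /M²/min)
    catalyst + added ligand ⇌ idle complex, settled at all times (K = 24000 /M)
    partner + precatalyst → catalyst + spent reagent (k = 4.10 /M/min)
    gas ⇌ partner, rate k5*(csat - [partner]) (kL = 1.00 /min)

The steady rate becomes right in maple near 5.00 h, where catalyst stands at 43.8% against 45.7% at 50.0 h, while birch's catalyst was still climbing from 15.3% at 0.750 h to 26.3% at 1.50 h. There, in maple, the left-handed substrate's half-life by its step is 0.64 h, shorter than the right-handed substrate's 1.8 h. Maple's 26% of right-handed substrate left, raised to s, gives 3.05% for the left-handed, and 2.3% stands. In the neighbour of maple charged with 0.014 mM of precatalyst, 76% raised to s gives 48.5%, and 46% stands.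

The readings were computed on assumed constants; scatter was added.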